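Each ring of the target is a 5-alkylresorcinol, a folded tetraketide: the chain-bearing carbon C1 of ring A and of ring B is a former ketone carbon, its ortho neighbour C2 a former ester-activated methylene, and the oxygens at C3 and C5 are former ketones. Both C1–C2 ring bonds are disconnected at once, giving an open-chain bis(3,5,7-trioxo methyl ester) that already holds the (Z)-C8'=C9' alkene and both heptamethylene arms, inherited from (Z)-octadec-9-enedioic acid. One base-mediated operation then runs two aldol cyclizations and aromatizations, closing both benzene rings. Saponification–decarboxylation and one monoacetylation of the symmetric tetraphenol finish the route.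

Key step: step 3

Assumption: (Z)-octadec-9-enedioic acid and methyl 3,5-dioxohexanoate are both bought; the target has no stereocentre, so the Z alkene, carried unchanged from the diacid, is the only stereochemical element.

Step 1
Reactants: 1 (9Z)-octadec-9-enedioic acid
Product: 3 (9Z)-N1,N18-dimethoxy-N1,N18-dimethyloctadec-9-enediamide, via bis(acylimidazole) 2 (not isolated)
Conditions: 1,1'-carbonyldiimidazole (2.3 equiv), CH2Cl2, rt; then MeNH(OMe)·HCl (2.6 equiv), rt
Reagents that add atoms: N,O-dimethylhydroxylamine hydrochloride, CNOC.Cl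
Why: Carbonyldiimidazole turns both carboxylic acids into acyl imidazolides, which the hydroxylamine displaces in a standard Weinreb amide coupling, and these neutral room-temperature conditions cannot move or isomerize the isolated Z alkene.

Step 2
Reactants: 3 (9Z)-N1,N18-dimethoxy-N1,N18-dimethyloctadec-9-enediamide; 4 methyl 3,5-dioxohexanoate
Product: 7 dimethyl (15Z)-3,5,7,24,26,28-hexaoxotriacont-15-enedioate, via trilithium trianion 5 (not isolated), via hexalithium bis-adduct 6 (not isolated)
Conditions: 4 (4 equiv), LiN(iPr)2 (12.2 equiv), THF, −78 to 0 °C; then 3 (1 equiv), −78 to 0 °C; poured into cold dilute aq. HCl (pH 3–4)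
Reagents that add atoms: none
Why: This is a Weinreb ketone synthesis with a polyketide trianion, in which the base removes the C2, C4 and finally the C6 protons of 4, the terminal C6 carbanion of 5 as the most nucleophilic site adds to each amide carbonyl, and the lithium-chelated tetrahedral adduct 6 resists over-addition and releases the C7 and C24 ketones only on acidic quench; crude 7 is freed from excess 4 and carried on without prolonged chromatography.

Step 3
Reactants: 7 dimethyl (15Z)-3,5,7,24,26,28-hexaoxotriacont-15-enedioate
Product: 9 dimethyl 6,6'-[(8Z)-hexadec-8-ene-1,16-diyl]bis(2,4-dihydroxybenzoate), via bis(aldol) 8 (not isolated)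
Conditions: Cs2CO3 (4 equiv), MeOH (0.05 M), 0 °C to rt; then methanolic HCl to pH 2, rt
Reagents that add atoms: none
Why: Carbonate equilibrates the enolates of each 3,5,7-trioxo ester terminus, and the C2 (C29) enolate, stabilized by the ester and the C3 (C28) ketone, adds to the C7 (C24) ketone to give the bis(aldol) 8, which loses water by β-elimination and tautomerizes at C3/C5 and C26/C28 to the two phenolic rings, acid work-up completing the dehydration. The closest known reaction is the biomimetic aldol cycloaromatization of 3,5,7-trioxoalkanoates to 6-alkyl-2,4-dihydroxybenzoates, performed here at two remote and independent chain ends. Ring A and ring B are each closed by a 6-exo-trig aldol addition (enolate carbon C2 onto C7, C29 onto C24), so each new bond joins the chain-bearing ring carbon to its ester-bearing ortho neighbour. No stereocentre is created in 9, because the carbinol and ester-bearing centres of 8 vanish on aromatization, and the Z alkene, seven methylenes from C7 and from C24, is neither conjugated nor acidified and keeps its geometry. The selectivity required is C-aldol closure in preference to Claisen attack of C6 on the ester (acylphloroglucinol) and to lactonization of the C5 enol oxygen onto the ester (4-hydroxy-2-pyranone): although C4 and C6 are the more acidic methylenes, their enolates have no six-membered closure onto a ketone, whereas C2 does, and the C7 ketone is a far better electrophile than the methyl ester, which a weak carbonate base in methanol does not drive to acyl transfer. Aromatization makes the aldol pathway irreversible and so funnels both termini to the same resorcylate.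

Step 4
Reactants: 9 dimethyl 6,6'-[(8Z)-hexadec-8-ene-1,16-diyl]bis(2,4-dihydroxybenzoate)
Product: 11 5,5'-[(8Z)-hexadec-8-ene-1,16-diyl]bis(benzene-1,3-diol), via bis(resorcylic acid) 10 (not isolated)
Conditions: KOH (2 M aq., 20 equiv), MeOH, reflux, Ar (degassed); then aq. HCl to pH 1–2, 80 °C
Reagents that add atoms: none
Why: Hot aqueous KOH saponifies the two hindered, hydrogen-bonded salicylate-type esters, and the resulting 2,4-dihydroxybenzoic acids 10 lose CO2 on warming in dilute acid through ipso protonation of the electron-rich ring (protodecarboxylation of β-resorcylic acids), while the isolated Z alkene is inert to both media and exclusion of air protects the phenolates.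

Step 5
Reactants: 11 5,5'-[(8Z)-hexadec-8-ene-1,16-diyl]bis(benzene-1,3-diol)
Product: 12 oncostemonol B, 3-[(8Z)-16-(3,5-dihydroxyphenyl)hexadec-8-en-1-yl]-5-hydroxyphenyl acetate
Conditions: Ac2O (0.8 equiv, slow addition), pyridine (3 equiv), THF, 0 °C; chromatography, recovered 11 recycled
Reagents that add atoms: acetic anhydride, CC(=O)OC(C)=O
Why: This is a pyridine-mediated O-acetylation of a phenol in which the four hydroxyls of 11 are symmetry-equivalent, so whichever reacts first gives 12, sub-stoichiometric anhydride limits statistical over-acetylation, and unreacted 11 together with over-acetylated material (returned to 11 by K2CO3/MeOH) is recycled.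

Compound list
1 | (9Z)-octadec-9-enedioic acid | OC(=O)CCCCCCC/C=C\CCCCCCCC(=O)O | starting material
2 | (9Z)-1,18-di(1H-imidazol-1-yl)octadec-9-ene-1,18-dione, the bis(acylimidazole) | O=C(CCCCCCC/C=C\CCCCCCCC(=O)n1ccnc1)n1ccnc1 | intermediate
3 | (9Z)-N1,N18-dimethoxy-N1,N18-dimethyloctadec-9-enediamide | CON(C)C(=O)CCCCCCC/C=C\CCCCCCCC(=O)N(C)OC | intermediate
4 | methyl 3,5-dioxohexanoate | COC(=O)CC(=O)CC(=O)C | starting material
5 | trilithium trianion (tris-enolate) of methyl 3,5-dioxohexanoate | [Li+].[Li+].[Li+].C=C([O-])C=C([O-])C=C([O-])OC | intermediate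
6 | hexalithium salt of the double tetrahedral adduct of 5 with 3 (two N-methoxy-N-methyl hemiaminal alkoxides, each next to a dienolate) | [Li+].[Li+].[Li+].[Li+].[Li+].[Li+].COC(=O)C=C([O-])C=C([O-])CC([O-])(N(C)OC)CCCCCCC/C=C\CCCCCCCC([O-])(N(C)OC)CC([O-])=CC([O-])=CC(=O)OC | intermediate
7 | dimethyl (15Z)-3,5,7,24,26,28-hexaoxotriacont-15-enedioate | COC(=O)CC(=O)CC(=O)CC(=O)CCCCCCC/C=C\CCCCCCCC(=O)CC(=O)CC(=O)CC(=O)OC | intermediate
8 | dimethyl 2,2'-[(8Z)-hexadec-8-ene-1,16-diyl]bis(2-hydroxy-4,6-dioxocyclohexane-1-carboxylate), the bis(aldol), transient ring centres undefined | COC(=O)C1C(=O)CC(=O)CC1(O)CCCCCCC/C=C\CCCCCCCC1(O)CC(=O)CC(=O)C1C(=O)OC | intermediate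
9 | dimethyl 6,6'-[(8Z)-hexadec-8-ene-1,16-diyl]bis(2,4-dihydroxybenzoate) | COC(=O)c1c(O)cc(O)cc1CCCCCCC/C=C\CCCCCCCc1cc(O)cc(O)c1C(=O)OC | intermediate
10 | 6,6'-[(8Z)-hexadec-8-ene-1,16-diyl]bis(2,4-dihydroxybenzoic acid) | OC(=O)c1c(O)cc(O)cc1CCCCCCC/C=C\CCCCCCCc1cc(O)cc(O)c1C(=O)O | intermediate
11 | 5,5'-[(8Z)-hexadec-8-ene-1,16-diyl]bis(benzene-1,3-diol) | Oc1cc(O)cc(CCCCCCC/C=C\CCCCCCCc2cc(O)cc(O)c2)c1 | intermediate
12 | oncostemonol B, 3-[(8Z)-16-(3,5-dihydroxyphenyl)hexadec-8-en-1-yl]-5-hydroxyphenyl acetate | CC(=O)Oc1cc(O)cc(CCCCCCC/C=C\CCCCCCCc2cc(O)cc(O)c2)c1 | target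

Total step count: 5
Longest linear sequence: 5 steps (1 to 12)

Steps most likely to fail

Step 3. The risk is closure through oxygen instead of carbon (lactonization of the C5 enol onto the ester), or clean reaction at only one terminus. The fallback sets out from 7 and drives both termini deliberately into the lactone manifold. Heating in xylene at about 140 °C with catalytic p-toluenesulfonic acid and removal of methanol should give the bis(pyranone) (10Z)-1,20-bis(4-hydroxy-2-oxo-2H-pyran-6-yl)icos-10-ene-2,19-dione F5. Aqueous KOH then opens both lactones to the salt of (15Z)-3,5,7,24,26,28-hexaoxotriacont-15-enedioic acid F6. Its carboxylate can neither lactonize nor accept a Claisen attack, so only the C2-to-C7 aldol remains, as in the known conversion of 6-(2-oxoalkyl)-4-hydroxy-2-pyranones into β-resorcylic acids. Acidification gives 10, where the route is rejoined and continues to 11 as in the second half of step 4.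

Step 2. The risk is incomplete double C-acylation, or proton transfer from the α-methylene of the amide to the strongly basic trianion, leaving mono-acylated material. The fallback sets out from 3 and exchanges the nucleophile for a carboxyl-masked synthon. The keto-dioxinone 2,2-dimethyl-6-(2-oxopropyl)-4H-1,3-dioxin-4-one F1 is made from commercial 2,2,6-trimethyl-4H-1,3-dioxin-4-one with LiN(SiMe3)2 and acetyl chloride. Two equivalents of LiN(iPr)2 convert it into the dilithium dienolate F2, whose terminal carbon acylates both amide groups of 3. This gives the bis(diketo-dioxinone) (12Z)-1,24-bis(2,2-dimethyl-4-oxo-4H-1,3-dioxin-6-yl)tetracos-12-ene-2,4,21,23-tetrone F3. Heating F3 in toluene with methanol at 110 °C expels acetone by retro-[4+2] fragmentation, and the bis(acylketene) (15Z)-3,5,7,24,26,28-hexaoxotriaconta-1,15,29-triene-1,30-dione F4 is captured by methanol. This returns the route to 7.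

Step 5. The risk is over-acetylation, with a statistical spread over mono-, di- and triacetates that is hard to separate. The fallback sets out from 11 and works by subtraction instead of addition. Exhaustive acetylation (Ac2O, pyridine) gives the air-stable, easily purified tetraacetate (8Z)-hexadec-8-ene-1,16-diylbis(benzene-5,1,3-triyl) tetraacetate F7. Controlled methanolysis (catalytic K2CO3, MeOH/THF, −10 °C, monitored, quenched with AcOH) removes the acetates one at a time. It passes through the triacetate 3-[(8Z)-16-(3,5-diacetoxyphenyl)hexadec-8-en-1-yl]-5-hydroxyphenyl acetate F8 and the bis(monoacetate) (8Z)-hexadec-8-ene-1,16-diylbis(5-hydroxy-3,1-phenylene) diacetate F9. A ring that already carries a free, partly ionized phenol should release its remaining acetate more slowly, so the sequence is expected to slow at F9 and again at 12. Compound 12 is isolated there, rejoining the route, and F9 and 11 are recycled.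

Further compounds
F1 | step 2 | 2,2-dimethyl-6-(2-oxopropyl)-4H-1,3-dioxin-4-one | CC(=O)CC1=CC(=O)OC(C)(C)O1
F2 | step 2 | dilithium dienolate of 2,2-dimethyl-6-(2-oxopropyl)-4H-1,3-dioxin-4-one | [Li+].[Li+].C=C([O-])C=C1C=C([O-])OC(C)(C)O1
F3 | step 2 | (12Z)-1,24-bis(2,2-dimethyl-4-oxo-4H-1,3-dioxin-6-yl)tetracos-12-ene-2,4,21,23-tetrone | CC1(C)OC(=O)C=C(CC(=O)CC(=O)CCCCCCC/C=C\CCCCCCCC(=O)CC(=O)CC2=CC(=O)OC(C)(C)O2)O1
F4 | step 2 | (15Z)-3,5,7,24,26,28-hexaoxotriaconta-1,15,29-triene-1,30-dione, the bis(acylketene) | O=C=CC(=O)CC(=O)CC(=O)CCCCCCC/C=C\CCCCCCCC(=O)CC(=O)CC(=O)C=C=O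
F5 | step 3 | (10Z)-1,20-bis(4-hydroxy-2-oxo-2H-pyran-6-yl)icos-10-ene-2,19-dione | O=C1C=C(O)C=C(CC(=O)CCCCCCC/C=C\CCCCCCCC(=O)CC2=CC(O)=CC(=O)O2)O1
F6 | step 3 | (15Z)-3,5,7,24,26,28-hexaoxotriacont-15-enedioic acid (formed as its potassium salt) | OC(=O)CC(=O)CC(=O)CC(=O)CCCCCCC/C=C\CCCCCCCC(=O)CC(=O)CC(=O)CC(=O)O
F7 | step 5 | (8Z)-hexadec-8-ene-1,16-diylbis(benzene-5,1,3-triyl) tetraacetate | CC(=O)Oc1cc(OC(C)=O)cc(CCCCCCC/C=C\CCCCCCCc2cc(OC(C)=O)cc(OC(C)=O)c2)c1
F8 | step 5 | 3-[(8Z)-16-(3,5-diacetoxyphenyl)hexadec-8-en-1-yl]-5-hydroxyphenyl acetate | CC(=O)Oc1cc(O)cc(CCCCCCC/C=C\CCCCCCCc2cc(OC(C)=O)cc(OC(C)=O)c2)c1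
F9 | step 5 | (8Z)-hexadec-8-ene-1,16-diylbis(5-hydroxy-3,1-phenylene) diacetate | CC(=O)Oc1cc(O)cc(CCCCCCC/C=C\CCCCCCCc2cc(O)cc(OC(C)=O)c2)c1
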